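**Plan**
- Cuts: first the C3–C1' bond between the quinone ring and the octadecyl chain. Then the difference between the oxygen substituents at C2 (OH) and C5 (OMe) is removed, which leads back to symmetric 2,5-dihydroxy-1,4-benzoquinone and 1-octadecanol.
- Enabling feature: HO–C2=C3(H)–C4=O of the six-membered ring is a vinylogous carboxylic acid, so C3 is an enol carbon. It condenses with an aldehyde to an ortho-quinone methide (C1'=C3 between C2=O and C4=O), whose C1' accepts hydride and restores the hydroxyquinone.
- MeO–C5=C6(H)–C1=O is only a vinylogous ester, so C6 stays silent. The methyl ether of the target itself acts as the blocking group, and nothing has to be removed afterwards.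
- Forward: the ring is bought ready-made. The sequence is double O-methylation, hydrolysis of one ether, oxidation of the alcohol to the aldehyde, then union of ring and chain as the last step, at the final oxidation level and without protecting groups.
- Stereochemistry: the target has no stereocentre and no stereogenic double bond, so nothing has to be controlled.

Key step: step 4

Remark on the chemistry: ring atoms carry the numbers of the name 2-hydroxy-5-methoxy-3-octadecyl-1,4-benzoquinone, C1' is the chain carbon on the ring, and the target is taken as the 2-hydroxy-1,4-quinone tautomer that is drawn.

Step 1
Reactants: 1 2,5-dihydroxy-1,4-benzoquinone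
Product: 2 2,5-dimethoxy-1,4-benzoquinone
Conditions: MeOH (solvent), conc. H2SO4 (cat.), reflux; product collected by filtration
Reagents that add atoms: methanol, CO
Why: Vinylogous Fischer esterification, in which each HO–C=C–C=O unit of 1 behaves like a carboxylic acid (acid-catalysed addition of methanol at the oxygen-bearing ring carbon, loss of water), and the sparingly soluble diether 2 should crystallise and pull the equilibrium.

Step 2
Reactants: 2 2,5-dimethoxy-1,4-benzoquinone
Product: 3 2-hydroxy-5-methoxy-1,4-benzoquinone
Conditions: NaOH (1.05 equiv, 1 M aq, slow addition), THF/H2O, 0 °C to rt; then 1 M HCl to pH 1–2
Reagents that add atoms: sodium hydroxide, [Na+].[OH-]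
Why: Saponification of a vinylogous ester by addition–elimination of hydroxide at the methoxy-bearing ring carbon, in which each hydrolysis consumes one hydroxide so that the base is the limiting reagent, and the quinonolate anion formed first repels a second hydroxide, which should stop the reaction at the monoether.

Step 3
Reactants: 4 1-octadecanol
Product: 5 octadecanal
Conditions: TEMPO (2,2,6,6-tetramethylpiperidin-1-oxyl, 10 mol %), PhI(OAc)2 (1.1 equiv), CH2Cl2, rt; short silica plug, used at once
Reagents that add atoms: none
Why: Oxoammonium-mediated alcohol oxidation (TEMPO with the trivalent iodine reagent PhI(OAc)2, Piancatelli–Margarita conditions), which in the absence of water forms no aldehyde hydrate and should therefore stop at the aldehyde.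

Step 4
Reactants: 3 2-hydroxy-5-methoxy-1,4-benzoquinone; 5 octadecanal (1.1 equiv)
Product: 7 irisoquin, via ortho-quinone methide 6 (not isolated)
Conditions: L-proline (20 mol %), Hantzsch ester (diethyl 2,6-dimethyl-1,4-dihydropyridine-3,5-dicarboxylate, 1.2 equiv, present from the start), CH2Cl2, 25 °C; work-up in air
Reagents that add atoms: none
Why: This is a three-component reductive alkylation (organocatalytic Knoevenagel condensation/transfer hydrogenation cascade), a reaction type established for 2-hydroxy-1,4-naphthoquinone and 2,5-dihydroxy-1,4-benzoquinone with aliphatic aldehydes. Proline turns 5 into an iminium ion, which is attacked by C3 of 3, the alpha carbon of the vinylogous acid HO–C2=C3(H)–C4=O, and loss of proline from the Mannich adduct gives the ortho-quinone methide 6. The exocyclic carbon C1' of 6 is a strong hydride acceptor because hydride delivery from the Hantzsch ester restores the hydroxyquinone, so 6 should be reduced as it forms and the resulting enolate is protonated to 7. The step needs site selectivity (C3 against C6), a single alkylation, and reduction of 6 faster than Michael addition of a second molecule of 3; the first two are secured by the C5 methyl ether, which leaves C6 as the alpha carbon of a non-ionisable vinylogous ester without enol character, and the third by the excess of Hantzsch ester present from the start. The low reduction potential of a quinone that carries one hydroxyl and one methoxyl group should keep the ring itself from being reduced by the dihydropyridine, and any hydroquinone that does form is reoxidised by air on work-up. No ring is closed and no stereocentre is created.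

**Compound list**
1 | 2,5-dihydroxy-1,4-benzoquinone | O=C1C=C(O)C(=O)C=C1O | starting material
2 | 2,5-dimethoxy-1,4-benzoquinone | COC1=CC(=O)C(OC)=CC1=O | intermediate
3 | 2-hydroxy-5-methoxy-1,4-benzoquinone | COC1=CC(=O)C(O)=CC1=O | intermediate
4 | 1-octadecanol | CCCCCCCCCCCCCCCCCCO | starting material
5 | octadecanal | CCCCCCCCCCCCCCCCCC=O | intermediate
6 | 5-methoxy-3-octadecylidenecyclohex-5-ene-1,2,4-trione (ortho-quinone methide, not isolated, geometry of the exocyclic double bond without consequence) | CCCCCCCCCCCCCCCCCC=C1C(=O)C(=O)C=C(OC)C1=O | intermediate
7 | irisoquin (2-hydroxy-5-methoxy-3-octadecyl-1,4-benzoquinone) | CCCCCCCCCCCCCCCCCCC1=C(O)C(=O)C=C(OC)C1=O | target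

Total step count: 4
Longest linear sequence: 3 steps (1 to 2 to 3 to 7). The branch 4 to 5 joins in step 4.

**Steps most likely to fail**

Risk 1, step 4. Several processes could divert the cascade:
- The quinone methide may be intercepted by a second molecule of 3 before hydride transfer.
- The quinone methide may isomerise to the 1-alkenyl quinone.
- The amine catalyst may be consumed by addition–elimination at the C5 methoxy carbon.
- The ring may be reduced prematurely by the dihydropyridine.

The fallback replaces the polar union with a radical one. It sets out from 1, which is used in excess and whose two ring C–H positions are equivalent by symmetry. Commercial nonadecanoic acid is decarboxylated with persulfate under catalysis by monovalent silver (AgNO3 cat., (NH4)2S2O8, MeCN/H2O, 70 °C; Kochi–Anderson/Jacobsen–Torssell type quinone alkylation). This should deliver the octadecyl radical to the quinone C–H and, after loss of an electron and a proton, give 2,5-dihydroxy-3-octadecyl-1,4-benzoquinone F1. Vinylogous Fischer esterification of F1 (MeOH, H2SO4 cat., reflux) should touch only the C5 hydroxyl. Addition of methanol at C2 is blocked by the neighbouring chain, as with 3-alkyl-2-hydroxynaphthoquinones. The fallback comes back to the route at 7.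

Risk 2, step 2. The second ether may be hydrolysed while undissolved 2 is still present, and the quinone may degrade in base. The fallback sets out from 2 and comes back at 3. It moves the attack from the ring carbon to the methyl carbon. LiI (1.1 equiv) in refluxing EtOAc, followed by dilute HCl, cleaves the vinylogous methyl ester by SN2 dealkylation, as in the LiI cleavage of methyl esters. The first cleavage expels a monoanion, whereas a second one would have to expel a much poorer dianionic leaving group, so it should stop after one ether. No compound outside the compound list arises (F0).

Risk 3, step 3. The alcohol may be over-oxidised through the hydrate, may form an ester through the hemiacetal, and the aldehyde may autoxidise or trimerise before use. The fallback approaches the aldehyde from the higher oxidation level. It sets out from 4, which is oxidised fully (TEMPO cat., NaOCl cat., NaClO2, MeCN/phosphate buffer, 35 °C) to octadecanoic acid F2. This is converted with 1,1'-carbonyldiimidazole and MeNH(OMe)·HCl in CH2Cl2 into N-methoxy-N-methyloctadecanamide F3. Reduction with i-Bu2AlH (THF, −78 °C) holds as the chelated tetrahedral adduct until work-up. It then releases the aldehyde just before the coupling and comes back to the route at 5.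

**Further compounds**
F1 | step 4 | 2,5-dihydroxy-3-octadecyl-1,4-benzoquinone | CCCCCCCCCCCCCCCCCCC1=C(O)C(=O)C=C(O)C1=O
F0 | step 2 | none | none
F2 | step 3 | octadecanoic acid | CCCCCCCCCCCCCCCCCC(=O)O
F3 | step 3 | N-methoxy-N-methyloctadecanamide | CCCCCCCCCCCCCCCCCC(=O)N(C)OC
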